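**Retrosynthetic overview**

1. The aryl ketone bond C5–C(=O) of the dihydrobenzofuran (benzene ring A, dihydrofuran ring B) is made last but one, by photo-Fries shift of the C6–O aryl ester 23. Ester 23 joins phenol 11 to the (S)-β-silyloxy acid 22, whose carbinol centre comes from Noyori hydrogenation of β-keto ester 19.
2. The plan rests on the O1–C2(H)–C(CH3)2OH unit of ring B. It is a constitutional isomer of the O1–C2(CH3)2–C3(H)OH unit of a 2,2-dimethylchroman-3-ol, which Jacobsen epoxidation of chromene 5 and benzylic hydrogenolysis should give in high enantiopurity.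
3. Ring B is therefore made by contraction of the pyran ring of mesylate 8: O1 displaces the C3 sulfonate with inversion, and water opens the oxiranium ion at the gem-dimethyl carbon (8 → 10).
4. Ring order: the pyran ring of 1 is bought and contracted to ring B in step 7. Pyran ring D of the second chroman (on benzene ring C) is closed by propargyl ether Claisen cyclisation in step 10. Rings A and C are bought as arenes, and the halves are joined in step 16.

Key step: step 7

Remark: 7-hydroxy-2,2-dimethylchroman-4-one (1) is taken as a catalogue compound; the sense of induction assumed is (R,R)-salen manganese catalyst → (3R,4R)-chromene oxide and (R)-BINAP–ruthenium → (S)-aryl carbinol, as for 2,2-dimethylchromenes and aroylacetates in general.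

**Route**

Step 1
Reactants: 1 7-hydroxy-2,2-dimethylchroman-4-one; 2 pivaloyl chloride
Product: 3 2,2-dimethyl-4-oxochroman-7-yl pivalate
Conditions: Et3N, DMAP (cat.), CH2Cl2, 0 °C → rt
Reagents that add atoms: none
Why: DMAP-catalysed O-acylation of the only hydroxyl group; the hindered aryl pivalate should survive borohydride, acid, buffered hypochlorite and aqueous solvolysis, and an acyloxy group donates far less into ring A than a free or alkylated phenol.

Step 2
Reactants: 3 2,2-dimethyl-4-oxochroman-7-yl pivalate
Product: 4 4-hydroxy-2,2-dimethylchroman-7-yl pivalate (racemic)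
Conditions: NaBH4, THF/MeOH, 0 °C
Reagents that add atoms: none
Why: Borohydride 1,2-reduction of the aryl ketone should be faster at 0 °C than methanolysis of the hindered pivalate; the racemic carbinol centre is removed in step 3.

Step 3
Reactants: 4 4-hydroxy-2,2-dimethylchroman-7-yl pivalate
Product: 5 2,2-dimethyl-2H-chromen-7-yl pivalate
Conditions: p-TsOH·H2O (cat.), toluene, reflux, Dean–Stark
Reagents that add atoms: none
Why: Acid-catalysed E1 dehydration of the benzylic alcohol (cation stabilised by O1 and the C7 oxygen) gives the conjugated C3=C4 alkene, with water removed azeotropically.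

Step 4
Reactants: 5 2,2-dimethyl-2H-chromen-7-yl pivalate
Product: 6 (3R,4R)-3,4-epoxy-2,2-dimethylchroman-7-yl pivalate
Conditions: aq. NaOCl (pH 11.3, Na2HPO4), (R,R)-[N,N'-bis(3,5-di-tert-butylsalicylidene)cyclohexane-1,2-diaminato]MnCl (C36H52ClMnN2O2, trivalent manganese, 4 mol %), 4-phenylpyridine N-oxide, CH2Cl2, 0 °C
Reagents that add atoms: sodium hypochlorite, [Na+].[O-]Cl
Why: Jacobsen–Katsuki epoxidation, for which cis-disubstituted aryl-conjugated alkenes of 2,2-dimethylchromenes are the best substrate class; the (R,R) ligand steers side-on approach to the oxo-manganese species so that oxygen is delivered to the face giving the (3R,4R)-epoxide, which fixes C3, and the acid-labile benzylic epoxide is carried on without silica chromatography.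

Step 5
Reactants: 6 (3R,4R)-3,4-epoxy-2,2-dimethylchroman-7-yl pivalate
Product: 7 (R)-3-hydroxy-2,2-dimethylchroman-7-yl pivalate
Conditions: H2 (1 atm), 10% Pd/C, EtOAc, rt
Reagents that add atoms: none
Why: Hydrogenolysis of a benzylic epoxide cleaves only the activated C4–O bond, so the C3–O bond and its configuration are untouched and the (3R,4R)-epoxide gives the (R)-alcohol.

Step 6
Reactants: 7 (R)-3-hydroxy-2,2-dimethylchroman-7-yl pivalate
Product: 8 (R)-2,2-dimethyl-3-(methylsulfonyloxy)chroman-7-yl pivalate
Conditions: MsCl, Et3N, CH2Cl2, 0 °C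
Reagents that add atoms: methanesulfonyl chloride, CS(=O)(=O)Cl
Why: O-sulfonylation through sulfene forms only the O–S bond, so C3 keeps its R configuration.

Step 7
Reactants: 8 (R)-2,2-dimethyl-3-(methylsulfonyloxy)chroman-7-yl pivalate
Product: 10 (S)-2-(2-hydroxypropan-2-yl)-2,3-dihydrobenzofuran-6-yl pivalate, via bicyclic oxiranium mesylate 9 (not isolated)
Conditions: H2O/(CF3)2CHOH (1:1), 2,6-lutidine, 60–80 °C
Reagents that add atoms: water, O
Why: In the half-chair with the C3 mesylate pseudo-equatorial, the O1–C2 ring bond lies antiperiplanar to C3–OMs, so a lone pair of O1 attacks C3 from the rear as mesylate leaves and gives oxiranium ion 9, whose long O–C(CH3)2 bond carries most of the positive charge. Water adds to that tertiary carbon and breaks the old O1–C2 bond, so O1 stays on the former C3 alone, the pyran ring becomes ring B, and the tertiary alcohol ends up outside the ring. The closest known reaction type is anchimerically assisted solvolysis with a 1,2-oxygen shift, as in contractions of tetrahydropyran-3-yl sulfonates to 2-(hydroxyalkyl)tetrahydrofurans and of 2,2-dimethylchroman-3-ol derivatives to 2-substituted dihydrobenzofurans. Ring B is closed by a 3-exo-tet O–C bond formation followed by opening of the three-membered ring at its other carbon, not by a direct five-ring cyclisation. The one new stereocentre, C2 of ring B, arises from C3 of 8 by a single stereospecific inversion, so the R centre set in step 4 becomes S. The step needs O1 participation to win over aryl participation from C4a, E2 loss to chromene 5 and proton loss from 9; the gem-dimethyl carbon stabilises the oxygen-bridged ion, the pivalate keeps the C7 oxygen (para to C4a) a weak donor, no acyl group para to O1 is present yet, and a hindered weak base in water-rich ionising solvent favours capture over elimination while keeping the product from re-ionising.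

Step 8
Reactants: 10 (S)-2-(2-hydroxypropan-2-yl)-2,3-dihydrobenzofuran-6-yl pivalate
Product: 11 (S)-2-(2-hydroxypropan-2-yl)-2,3-dihydrobenzofuran-6-ol
Conditions: K2CO3, MeOH, rt; aq. NH4Cl
Reagents that add atoms: none
Why: Base-mediated transesterification of the aryl ester (phenoxide leaving group) frees the phenol, while the tertiary alcohol and the C2 centre are inert.

Step 9
Reactants: 12 1-(4-hydroxyphenyl)ethanone; 13 3-chloro-3-methylbut-1-yne
Product: 14 1-[4-(2-methylbut-3-yn-2-yloxy)phenyl]ethanone
Conditions: DBU, CuCl2·2H2O (cat.), MeCN, 0 °C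
Reagents that add atoms: none
Why: Copper-catalysed propargylic etherification of the phenol, a substitution that works well with electron-poor phenols and tertiary propargylic chlorides.

Step 10
Reactants: 14 1-[4-(2-methylbut-3-yn-2-yloxy)phenyl]ethanone
Product: 16 1-(2,2-dimethyl-2H-chromen-6-yl)ethanone, via allenylphenol 15 (not isolated)
Conditions: N,N-diethylaniline, 190 °C
Reagents that add atoms: none
Why: Aromatic propargyl Claisen rearrangement to the ortho-allenylphenol, then 1,5-hydrogen shift and 6π-oxa-electrocyclisation, closes pyran ring D; the two ortho positions are equivalent.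

Step 11
Reactants: 16 1-(2,2-dimethyl-2H-chromen-6-yl)ethanone
Product: 17 1-(2,2-dimethylchroman-6-yl)ethanone
Conditions: H2 (1 atm), 10% Pd/C, EtOAc, rt, stopped after one equivalent of H2
Reagents that add atoms: none
Why: Catalytic hydrogenation of the styrene-type C3=C4 bond is much faster than reduction of the aryl ketone.

Step 12
Reactants: 17 1-(2,2-dimethylchroman-6-yl)ethanone; 18 dimethyl carbonate
Product: 19 methyl 3-(2,2-dimethylchroman-6-yl)-3-oxopropanoate
Conditions: NaH, toluene, 90 °C; then AcOH
Reagents that add atoms: none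
Why: Crossed Claisen condensation of the methyl ketone enolate with dimethyl carbonate, driven by deprotonation of the β-keto ester formed.

Step 13
Reactants: 19 methyl 3-(2,2-dimethylchroman-6-yl)-3-oxopropanoate
Product: 20 methyl (S)-3-(2,2-dimethylchroman-6-yl)-3-hydroxypropanoate
Conditions: H2 (50 bar), [RuCl(p-cymene)((R)-BINAP)]Cl (divalent ruthenium, 1 mol %; BINAP = 2,2'-bis(diphenylphosphino)-1,1'-binaphthyl), MeOH, 50 °C
Reagents that add atoms: none
Why: Noyori asymmetric hydrogenation of a β-keto ester through the ester-chelated ruthenium hydride; the (R)-ligand delivers hydride in the same spatial sense that gives (R)-3-hydroxybutanoates, which for an aryl ketone (aryl outranks CH2CO2Me) is the (S)-carbinol.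

Step 14
Reactants: 20 methyl (S)-3-(2,2-dimethylchroman-6-yl)-3-hydroxypropanoate
Product: 21 methyl (S)-3-(tert-butyldimethylsilyloxy)-3-(2,2-dimethylchroman-6-yl)propanoate
Conditions: TBSCl, imidazole, DMF, rt
Reagents that add atoms: tert-butyldimethylsilyl chloride, CC(C)(C)[Si](C)(C)Cl
Why: Imidazole-promoted O-silylation of the secondary alcohol; the ether keeps the hydroxyl from self-acylation in step 16 and leaves the stereocentre untouched.

Step 15
Reactants: 21 methyl (S)-3-(tert-butyldimethylsilyloxy)-3-(2,2-dimethylchroman-6-yl)propanoate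
Product: 22 (S)-3-(tert-butyldimethylsilyloxy)-3-(2,2-dimethylchroman-6-yl)propanoic acid
Conditions: LiOH·H2O, THF/MeOH/H2O, 0 °C → rt; then 1 M HCl to pH 4 at 0 °C
Reagents that add atoms: lithium hydroxide, [Li+].[OH-]
Why: Saponification of the methyl ester; silyloxide is a poor leaving group, so E1cB loss to the cinnamate should be slow at this temperature and the carbinol centre is not involved.

Step 16
Reactants: 11 (S)-2-(2-hydroxypropan-2-yl)-2,3-dihydrobenzofuran-6-ol; 22 (S)-3-(tert-butyldimethylsilyloxy)-3-(2,2-dimethylchroman-6-yl)propanoic acid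
Product: 23 (S)-2-(2-hydroxypropan-2-yl)-2,3-dihydrobenzofuran-6-yl (S)-3-(tert-butyldimethylsilyloxy)-3-(2,2-dimethylchroman-6-yl)propanoate
Conditions: DCC, DMAP (10 mol %), CH2Cl2, 0 °C → rt
Reagents that add atoms: none
Why: Steglich esterification; the phenol is acylated far faster than the hindered tertiary alcohol, and neither stereocentre is touched.

Step 17
Reactants: 23 (S)-2-(2-hydroxypropan-2-yl)-2,3-dihydrobenzofuran-6-yl (S)-3-(tert-butyldimethylsilyloxy)-3-(2,2-dimethylchroman-6-yl)propanoate
Product: 24 (S)-3-(tert-butyldimethylsilyloxy)-3-(2,2-dimethylchroman-6-yl)-1-[(S)-6-hydroxy-2-(2-hydroxypropan-2-yl)-2,3-dihydrobenzofuran-5-yl]propan-1-one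
Conditions: hν (254 nm, low-pressure Hg lamp, quartz), degassed MeCN (dilute), rt
Reagents that add atoms: none
Why: Photo-Fries rearrangement: homolysis of the ArO–C(=O) bond gives a caged phenoxyl/acyl radical pair that should recombine at C5, the unhindered ortho carbon para to O1 (the para carbon C3a is substituted and C7 is flanked by two oxygens), and tautomerisation gives the hydrogen-bonded, photostable ortho-hydroxyaryl ketone.

Step 18
Reactants: 24 (S)-3-(tert-butyldimethylsilyloxy)-3-(2,2-dimethylchroman-6-yl)-1-[(S)-6-hydroxy-2-(2-hydroxypropan-2-yl)-2,3-dihydrobenzofuran-5-yl]propan-1-one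
Product: 25 (S)-3-(2,2-dimethylchroman-6-yl)-3-hydroxy-1-[(S)-6-hydroxy-2-(2-hydroxypropan-2-yl)-2,3-dihydrobenzofuran-5-yl]propan-1-one (CNP0419761.2)
Conditions: HF·pyridine, pyridine, THF, 0 °C → rt
Reagents that add atoms: none
Why: Fluoride-driven Si–O cleavage under pyridine-buffered conditions, chosen to avoid the base-induced retro-aldol and dehydration/oxa-Michael (flavanone) pathways open to a 2'-hydroxy β-hydroxy ketone.

**Compound list**

1 | 7-hydroxy-2,2-dimethylchroman-4-one | CC1(C)CC(=O)c2ccc(O)cc2O1 | starting material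
2 | pivaloyl chloride | CC(C)(C)C(Cl)=O | starting material
3 | 2,2-dimethyl-4-oxochroman-7-yl pivalate | CC1(C)CC(=O)c2ccc(OC(=O)C(C)(C)C)cc2O1 | intermediate
4 | 4-hydroxy-2,2-dimethylchroman-7-yl pivalate (racemic) | CC1(C)CC(O)c2ccc(OC(=O)C(C)(C)C)cc2O1 | intermediate
5 | 2,2-dimethyl-2H-chromen-7-yl pivalate | CC1(C)C=Cc2ccc(OC(=O)C(C)(C)C)cc2O1 | intermediate
6 | (3R,4R)-3,4-epoxy-2,2-dimethylchroman-7-yl pivalate | CC1(C)Oc2cc(OC(=O)C(C)(C)C)ccc2[C@H]3O[C@H]31 | intermediate
7 | (R)-3-hydroxy-2,2-dimethylchroman-7-yl pivalate | O[C@@H]1Cc2ccc(OC(=O)C(C)(C)C)cc2OC1(C)C | intermediate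
8 | (R)-2,2-dimethyl-3-(methylsulfonyloxy)chroman-7-yl pivalate | CS(=O)(=O)O[C@@H]1Cc2ccc(OC(=O)C(C)(C)C)cc2OC1(C)C | intermediate
9 | bicyclic oxiranium ion (O1 bonded to C8a, to C(CH3)2 and to the former C3, S at that carbon), mesylate ion pair, not isolated | CC1(C)[O+]2c3cc(OC(=O)C(C)(C)C)ccc3C[C@@H]12.CS(=O)(=O)[O-] | intermediate
10 | (S)-2-(2-hydroxypropan-2-yl)-2,3-dihydrobenzofuran-6-yl pivalate | CC(C)(C)C(=O)Oc1ccc2c(c1)O[C@H](C(C)(C)O)C2 | intermediate
11 | (S)-2-(2-hydroxypropan-2-yl)-2,3-dihydrobenzofuran-6-ol | Oc1ccc2c(c1)O[C@H](C(C)(C)O)C2 | intermediate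
12 | 1-(4-hydroxyphenyl)ethanone | CC(=O)c1ccc(O)cc1 | starting material
13 | 3-chloro-3-methylbut-1-yne | C#CC(C)(C)Cl | starting material
14 | 1-[4-(2-methylbut-3-yn-2-yloxy)phenyl]ethanone | CC(=O)c1ccc(OC(C)(C)C#C)cc1 | intermediate
15 | 1-[4-hydroxy-3-(3-methylbuta-1,2-dien-1-yl)phenyl]ethanone (allenylphenol, not isolated) | CC(=O)c1ccc(O)c(C=C=C(C)C)c1 | intermediate
16 | 1-(2,2-dimethyl-2H-chromen-6-yl)ethanone | CC(=O)c1ccc2OC(C)(C)C=Cc2c1 | intermediate
17 | 1-(2,2-dimethylchroman-6-yl)ethanone | CC(=O)c1ccc2OC(C)(C)CCc2c1 | intermediate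
18 | dimethyl carbonate | COC(=O)OC | starting material
19 | methyl 3-(2,2-dimethylchroman-6-yl)-3-oxopropanoate | COC(=O)CC(=O)c1ccc2OC(C)(C)CCc2c1 | intermediate
20 | methyl (S)-3-(2,2-dimethylchroman-6-yl)-3-hydroxypropanoate | CC1(C)CCc2cc([C@@H](O)CC(=O)OC)ccc2O1 | intermediate
21 | methyl (S)-3-(tert-butyldimethylsilyloxy)-3-(2,2-dimethylchroman-6-yl)propanoate | CC1(C)CCc2cc([C@@H](O[Si](C)(C)C(C)(C)C)CC(=O)OC)ccc2O1 | intermediate
22 | (S)-3-(tert-butyldimethylsilyloxy)-3-(2,2-dimethylchroman-6-yl)propanoic acid | CC1(C)CCc2cc([C@@H](O[Si](C)(C)C(C)(C)C)CC(=O)O)ccc2O1 | intermediate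
23 | (S)-2-(2-hydroxypropan-2-yl)-2,3-dihydrobenzofuran-6-yl (S)-3-(tert-butyldimethylsilyloxy)-3-(2,2-dimethylchroman-6-yl)propanoate | CC1(C)CCc2cc([C@@H](O[Si](C)(C)C(C)(C)C)CC(=O)Oc3ccc4c(c3)O[C@H](C(C)(C)O)C4)ccc2O1 | intermediate
24 | (S)-3-(tert-butyldimethylsilyloxy)-3-(2,2-dimethylchroman-6-yl)-1-[(S)-6-hydroxy-2-(2-hydroxypropan-2-yl)-2,3-dihydrobenzofuran-5-yl]propan-1-one | CC1(C)CCc2cc([C@@H](O[Si](C)(C)C(C)(C)C)CC(=O)c3cc4c(cc3O)O[C@H](C(C)(C)O)C4)ccc2O1 | intermediate
25 | (S)-3-(2,2-dimethylchroman-6-yl)-3-hydroxy-1-[(S)-6-hydroxy-2-(2-hydroxypropan-2-yl)-2,3-dihydrobenzofuran-5-yl]propan-1-one | CC1(C)CCc2cc([C@@H](O)CC(=O)c3cc4c(cc3O)O[C@H](C(C)(C)O)C4)ccc2O1 | target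

**Step count**

Total step count: 18. Longest linear sequence: 11 steps (steps 1–8, then 16–18); the acid branch (steps 9–15) joins at step 16.

**Steps most likely to fail**

Step 7. Ionisation of the mesylate may be too slow in the water-rich medium, the bridged ion may lose a methyl proton faster than water adds, or the pivalate may hydrolyse before ionisation and so increase aryl participation. The fallback sets out from chromanol 7 and separates the contraction from the hydration. Triflation under anhydrous conditions (Tf2O, 2,6-lutidine, CH2Cl2, −78 → 0 °C) gives a far better leaving group that should ionise below 0 °C through the same O1 shift. With no nucleophile present the ion should collapse by proton loss to (S)-2-(prop-1-en-2-yl)-2,3-dihydrobenzofuran-6-yl pivalate F1. Mukaiyama hydration of the 1,1-disubstituted alkene (Co(acac)2, divalent cobalt, PhSiH3, O2, i-PrOH/THF, rt; Na2S2O3 work-up) should then place the hydroxyl on the tertiary carbon, and the route is rejoined at 10.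

Step 17. Recombination of the radical pair may be poorly selective between C5 and C7, the acyl radical may escape the solvent cage (returning phenol 11), or the second arene may take up the light. The fallback sets out from phenol 11 and forms the aryl ketone bond by organolithium acylation. Bromination para to O1 (NBS, MeCN, 0 °C) should give (S)-5-bromo-2-(2-hydroxypropan-2-yl)-2,3-dihydrobenzofuran-6-ol F2. Allylation of the phenol (allyl bromide, K2CO3, acetone) gives (S)-2-[6-(allyloxy)-5-bromo-2,3-dihydrobenzofuran-2-yl]propan-2-ol F3. Acid 22 is converted (MeNHOMe·HCl, EDC·HCl, i-Pr2NEt, CH2Cl2) into (S)-3-(tert-butyldimethylsilyloxy)-3-(2,2-dimethylchroman-6-yl)-N-methoxy-N-methylpropanamide F4. F3 is treated with MeLi (one equivalent, for the tertiary alkoxide) and then t-BuLi (two equivalents) in THF at −78 °C, and the aryllithium is added to F4 at −78 °C. This should give (S)-1-[(S)-6-(allyloxy)-2-(2-hydroxypropan-2-yl)-2,3-dihydrobenzofuran-5-yl]-3-(tert-butyldimethylsilyloxy)-3-(2,2-dimethylchroman-6-yl)propan-1-one F5. Deallylation (Pd(PPh3)4, zerovalent palladium, morpholine, THF, rt) rejoins the route at 24.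

Step 18. Fluoride treatment of the 2'-hydroxy β-hydroxy ketone may trigger dehydration to the chalcone with oxa-Michael closure to a flavanone, or retro-aldol cleavage. The fallback sets out from ester 23 and reverses the order of the last two operations. Desilylation at the ester stage (HF·pyridine, pyridine, THF, 0 °C → rt), where no ortho-hydroxy ketone is present, should give (S)-2-(2-hydroxypropan-2-yl)-2,3-dihydrobenzofuran-6-yl (S)-3-(2,2-dimethylchroman-6-yl)-3-hydroxypropanoate F6. Photo-Fries rearrangement of F6 (hν 254 nm, degassed MeCN, rt) then forms the sensitive β-hydroxy ketone under neutral conditions, and the route is rejoined at 25.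

**Further compounds**

F1 | step 7 | (S)-2-(prop-1-en-2-yl)-2,3-dihydrobenzofuran-6-yl pivalate | CC(C)(C)C(=O)Oc1ccc2c(c1)O[C@H](C(C)=C)C2
F2 | step 17 | (S)-5-bromo-2-(2-hydroxypropan-2-yl)-2,3-dihydrobenzofuran-6-ol | Brc1cc2c(cc1O)O[C@H](C(C)(C)O)C2
F3 | step 17 | (S)-2-[6-(allyloxy)-5-bromo-2,3-dihydrobenzofuran-2-yl]propan-2-ol | Brc1cc2c(cc1OCC=C)O[C@H](C(C)(C)O)C2
F4 | step 17 | (S)-3-(tert-butyldimethylsilyloxy)-3-(2,2-dimethylchroman-6-yl)-N-methoxy-N-methylpropanamide | CC1(C)CCc2cc([C@@H](O[Si](C)(C)C(C)(C)C)CC(=O)N(C)OC)ccc2O1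
F5 | step 17 | (S)-1-[(S)-6-(allyloxy)-2-(2-hydroxypropan-2-yl)-2,3-dihydrobenzofuran-5-yl]-3-(tert-butyldimethylsilyloxy)-3-(2,2-dimethylchroman-6-yl)propan-1-one | CC1(C)CCc2cc([C@@H](O[Si](C)(C)C(C)(C)C)CC(=O)c3cc4c(cc3OCC=C)O[C@H](C(C)(C)O)C4)ccc2O1
F6 | step 18 | (S)-2-(2-hydroxypropan-2-yl)-2,3-dihydrobenzofuran-6-yl (S)-3-(2,2-dimethylchroman-6-yl)-3-hydroxypropanoate | CC1(C)CCc2cc([C@@H](O)CC(=O)Oc3ccc4c(c3)O[C@H](C(C)(C)O)C4)ccc2O1
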